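**Retrosynthetic overview**

1. Numbering: ring A is the cyclodecadiene C1–C10 (C1=C2 E, C3–OAc, C4=C5 Z, C6–O, C8–OAng, C10 carbinol); ring B is the γ-lactone O–C12(=O)–C11(=C13H2)–C7–C6. Last disconnections are the C3 acetate and ring A at C3–C4 (Nozaki–Hiyama–Kishi closure of a Z-alkenyl iodide onto an E-enal).
2. Key disconnection is C7–C11. Ring B is closed by a 5-exo epoxide opening of an O6 phosphonoacetate, telescoped with Horner–Wadsworth–Emmons methylenation. One operation on an acyclic epoxy ester should give the C7–C11 bond, the cis ring fusion, the C7 centre, the free C8–OH and the C13 methylene.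
3. Enabling feature: C7, the fusion carbon shared by rings A and B, lies between two oxygen-bearing carbons (C6–O of the lactone, C8–O of the angelate), with H6/H7 cis and C7–C11 anti to C8–O. This is the retron of a threo cis-2,3-epoxy alcohol (C6–OH, C7–C8 oxirane) whose O6 carries the C11 nucleophile.
4. The epoxy alcohol comes from a Z,Z-dienol, made by asymmetric alkynylation of (Z)-3-iodobut-2-enal (C4–C6 and the C4 methyl, from but-2-yn-1-ol) with an alkyne (C7–C10 and C1, C10 centre from (R)-linalool), then cis-semireduction. C2 and C3 come from acrolein diethyl acetal by cross-metathesis.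
5. Order of ring formation: ring B (step 12), then ring A (step 15).

Key step: step 12

Remark: the structure is read as 3R,6R,7S,8R,10R with H6 and H7 cis (cis-fused lactone), 4Z and 1(2)E; this isomer is the one planned for.

**Step 1**
Reactants: 1 (R)-(−)-linalool
Product: 2 triethyl{[(3R)-3,7-dimethylocta-1,6-dien-3-yl]oxy}silane
Conditions: Et3SiOTf, 2,6-lutidine, CH2Cl2, −78 → 0 °C
Reagents that add atoms: triethylsilyl triflate, CC[Si](CC)(CC)OS(=O)(=O)C(F)(F)F
Why: Silyl triflate silylation of a tertiary alcohol with a hindered pyridine base masks the C10 hydroxyl, so that step 2 should give a free aldehyde and not a lactol; no stereocentre is touched.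

**Step 2**
Reactants: 2 triethyl{[(3R)-3,7-dimethylocta-1,6-dien-3-yl]oxy}silane
Product: 3 (4R)-4-methyl-4-[(triethylsilyl)oxy]hex-5-enal
Conditions: O3, pyridine, CH2Cl2, Sudan Red 7B (end-point dye), −78 °C
Reagents that add atoms: ozone, [O-][O+]=O
Why: Pyridine-promoted reductive ozonolysis should cleave the electron-rich trisubstituted alkene much faster than the vinyl group next to the quaternary silyloxy carbon and deliver the aldehyde (C7) directly.

**Step 3**
Reactants: 3 (4R)-4-methyl-4-[(triethylsilyl)oxy]hex-5-enal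
Product: 5 triethyl{[(3R)-3-methylhex-1-en-5-yn-3-yl]oxy}silane, via enol nonaflate 4 (not isolated)
Conditions: nonafluorobutanesulfonyl fluoride (NfF), phosphazene base P2-Et, DMF, −20 °C → rt
Reagents that add atoms: none
Why: One-pot enol nonaflate formation and phosphazene-induced β-elimination (non-homologating aldehyde-to-alkyne conversion through an alkenyl sulfonate) should turn the CH2–CHO end into the C8≡C7–H alkyne without touching the silyl ether.

**Step 4**
Reactants: 6 but-2-yn-1-ol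
Product: 8 (2Z)-3-iodobut-2-en-1-ol, via cyclic vinylalanate 7 (not isolated)
Conditions: NaAlH2(OCH2CH2OCH3)2, Et2O, 0 °C → rt; then I2, THF, −78 → 0 °C
Reagents that add atoms: iodine, II
Why: Hydroxyl-directed trans-hydroalumination of the propargylic alcohol followed by iodinolysis of the C–Al bond with retention places iodine on C4 cis to the carbinol carbon, which fixes the Z geometry of the later C4=C5 bond.

**Step 5**
Reactants: 8 (2Z)-3-iodobut-2-en-1-ol
Product: 9 (2Z)-3-iodobut-2-enal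
Conditions: MnO2, CH2Cl2, rt, dark
Reagents that add atoms: none
Why: MnO2 oxidation of an allylic alcohol gives the enal under neutral conditions that should not isomerise the Z-β-iodo enal.

**Step 6**
Reactants: 5 triethyl{[(3R)-3-methylhex-1-en-5-yn-3-yl]oxy}silane, 9 (2Z)-3-iodobut-2-enal
Product: 11 (2Z,4R,8R)-2-iodo-8-methyl-8-[(triethylsilyl)oxy]deca-2,9-dien-5-yn-4-ol, via methylzinc acetylide 10 (not isolated)
Conditions: (S,S)-ProPhenol (20 mol %), Me2Zn, Ph3P=O, toluene, 4 °C
Reagents that add atoms: none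
Why: Zinc–ProPhenol-catalysed enantioselective alkynylation of an α,β-unsaturated aldehyde sets C6 by catalyst-controlled addition to the Si face of 9; the (S,S)-ligand is chosen for this face on the model that the (R,R)-ligand attacks the Re face, and its antipode is equally available.

**Step 7**
Reactants: 11 (2Z,4R,8R)-2-iodo-8-methyl-8-[(triethylsilyl)oxy]deca-2,9-dien-5-yn-4-ol
Product: 12 (2Z,4S,5Z,8R)-2-iodo-8-methyl-8-[(triethylsilyl)oxy]deca-2,5,9-trien-4-ol
Conditions: Zn dust activated with Cu(OAc)2 and AgNO3, MeOH/H2O/THF, 40 °C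
Reagents that add atoms: none
Why: Activated-zinc cis-semireduction of a propargylic alcohol (Näf–Boland-type) should give the Z-alkene C7=C8 by syn delivery of two hydrogens and avoids palladium, which would hydrogenolyse the alkenyl iodide (the C6 descriptor changes only through priorities).

**Step 8**
Reactants: 12 (2Z,4S,5Z,8R)-2-iodo-8-methyl-8-[(triethylsilyl)oxy]deca-2,5,9-trien-4-ol
Product: 13 (1R,2Z)-3-iodo-1-[(2S,3R)-3-{(2R)-2-methyl-2-[(triethylsilyl)oxy]but-3-en-1-yl}oxiran-2-yl]but-2-en-1-ol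
Conditions: mCPBA, NaHCO3, CH2Cl2, 0 °C
Reagents that add atoms: 3-chloroperoxybenzoic acid, OOC(=O)c1cccc(Cl)c1
Why: In this hydroxyl-directed peracid epoxidation (Henbest), A(1,3) strain of the Z-allylic alcohol holds H6 in the alkene plane, so the hydrogen-bonded peracid should attack the face syn to the hydroxyl and give the threo cis-epoxide (C7 and C8 set), while the iodine-deactivated C4=C5 bond and the undirected vinyl group react far more slowly.

**Step 9**
Reactants: 13 (1R,2Z)-3-iodo-1-[(2S,3R)-3-{(2R)-2-methyl-2-[(triethylsilyl)oxy]but-3-en-1-yl}oxiran-2-yl]but-2-en-1-ol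
Product: 14 (1R,2Z)-1-{(2S,3R)-3-[(2R)-2-hydroxy-2-methylbut-3-en-1-yl]oxiran-2-yl}-3-iodobut-2-en-1-ol
Conditions: Bu4NF, AcOH, THF, 0 °C → rt
Reagents that add atoms: none
Why: Fluoride cleavage of the tertiary silyl ether, buffered with AcOH so that neither Payne rearrangement nor epoxide opening intervenes, frees the C10 hydroxyl that the metathesis needs.

**Step 10**
Reactants: 14 (1R,2Z)-1-{(2S,3R)-3-[(2R)-2-hydroxy-2-methylbut-3-en-1-yl]oxiran-2-yl}-3-iodobut-2-en-1-ol, 15 acrolein diethyl acetal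
Product: 16 (1R,2Z)-1-{(2S,3R)-3-[(2R,3E)-5,5-diethoxy-2-hydroxy-2-methylpent-3-en-1-yl]oxiran-2-yl}-3-iodobut-2-en-1-ol
Conditions: second-generation Hoveyda–Grubbs catalyst RuCl2(H2IMes)(=CH-C6H4-2-OiPr) (5 mol %), CH2Cl2, 40 °C
Reagents that add atoms: none
Why: Olefin cross-metathesis of the vinyl group of a free tertiary allylic alcohol with an acrolein acetal should give the E-alkene C1=C2 and bring in C2 and C3 with C3 as a masked aldehyde; the trisubstituted alkenyl iodide is inert to the ruthenium carbene, and no acrylate-type alkene is yet present to compete.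

**Step 11**
Reactants: 16 (1R,2Z)-1-{(2S,3R)-3-[(2R,3E)-5,5-diethoxy-2-hydroxy-2-methylpent-3-en-1-yl]oxiran-2-yl}-3-iodobut-2-en-1-ol, 17 (diethoxyphosphoryl)acetic acid
Product: 18 (1R,2Z)-1-{(2R,3R)-3-[(2R,3E)-5,5-diethoxy-2-hydroxy-2-methylpent-3-en-1-yl]oxiran-2-yl}-3-iodobut-2-en-1-yl (diethoxyphosphoryl)acetate
Conditions: DCC, DMAP (cat.), CH2Cl2, 0 °C → rt
Reagents that add atoms: none
Why: Steglich esterification should acylate the secondary C6 hydroxyl and leave the tertiary C10 hydroxyl free, which puts the C11–C12 unit on O6 (the oxirane descriptor at C7 changes only through priorities).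

**Step 12**
Reactants: 18 (1R,2Z)-1-{(2R,3R)-3-[(2R,3E)-5,5-diethoxy-2-hydroxy-2-methylpent-3-en-1-yl]oxiran-2-yl}-3-iodobut-2-en-1-yl (diethoxyphosphoryl)acetate
Product: 20 (4S,5S)-4-[(1R,3R,4E)-6,6-diethoxy-1,3-dihydroxy-3-methylhex-4-en-1-yl]-5-[(1Z)-2-iodoprop-1-en-1-yl]-3-methylideneoxolan-2-one, via phosphono lactone anion 19 (not isolated)
Conditions: KOtBu (1.05 equiv), THF, −78 °C → rt; then (CH2O)n, 0 °C → rt; pH 7 buffer
Reagents that add atoms: formaldehyde (as paraformaldehyde), C=O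
Why: KOtBu removes the proton between phosphorus and the ester carbonyl, and the carbanion C11 attacks C7 from the side opposite the oxirane C7–O bond (the ester turning into the rotamer that every lactone-forming C–C closure needs); the C8 alkoxide so released is quenched at once by the still acidic C11–H to give anion 19, which paraformaldehyde converts into the C11=C13 methylene by Horner–Wadsworth–Emmons olefination. The closest known reaction types are the exo cyclisation of epoxides by tethered stabilised carbanions (Stork-type), the epoxide alkylation of phosphonoacetate anions that opens the Wadsworth–Emmons cyclopropanation, and the telescoped intramolecular Michael/olefination lactone annulations of phosphonoacetate esters. Ring B closes in the 5-exo-tet mode. C7 is set by stereospecific SN2 inversion, so the threo cis-epoxide of step 8 becomes H6/H7 cis with C7–C11 anti to C8–O, while C8 keeps the oxirane configuration and C6 is untouched. The step needs attack at C7 and not at C8 (6-endo) and needs the freed alkoxide to stay away from phosphorus (cyclopropane collapse) and from C12 (translactonisation): only C7 lets the three-atom ester tether reach the backside trajectory, and one equivalent of base at low temperature leaves O8 protonated once the carbanion has formed.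

**Step 13**
Reactants: 20 (4S,5S)-4-[(1R,3R,4E)-6,6-diethoxy-1,3-dihydroxy-3-methylhex-4-en-1-yl]-5-[(1Z)-2-iodoprop-1-en-1-yl]-3-methylideneoxolan-2-one, 21 angelic acid
Product: 22 (1R,3R,4E)-6,6-diethoxy-3-hydroxy-1-{(2S,3S)-2-[(1Z)-2-iodoprop-1-en-1-yl]-4-methylidene-5-oxooxolan-3-yl}-3-methylhex-4-en-1-yl (2Z)-2-methylbut-2-enoate
Conditions: 2,4,6-trichlorobenzoyl chloride, Et3N, toluene, rt; then 20, 75 °C (no DMAP)
Reagents that add atoms: none
Why: Yamaguchi mixed-anhydride esterification without DMAP, the usual way to make angelates without isomerisation to the tiglate, should acylate the secondary C8 hydroxyl while the tertiary C10 hydroxyl does not react.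

**Step 14**
Reactants: 22 (1R,3R,4E)-6,6-diethoxy-3-hydroxy-1-{(2S,3S)-2-[(1Z)-2-iodoprop-1-en-1-yl]-4-methylidene-5-oxooxolan-3-yl}-3-methylhex-4-en-1-yl (2Z)-2-methylbut-2-enoate
Product: 23 (1R,3R,4E)-3-hydroxy-1-{(2S,3S)-2-[(1Z)-2-iodoprop-1-en-1-yl]-4-methylidene-5-oxooxolan-3-yl}-3-methyl-6-oxohex-4-en-1-yl (2Z)-2-methylbut-2-enoate
Conditions: PPTS, acetone/H2O, rt
Reagents that add atoms: water, O
Why: Mild acid hydrolysis of an enal acetal should release the E-enal (C3 aldehyde) and leave the lactone, the angelate and the alkenyl iodide alone.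

**Step 15**
Reactants: 23 (1R,3R,4E)-3-hydroxy-1-{(2S,3S)-2-[(1Z)-2-iodoprop-1-en-1-yl]-4-methylidene-5-oxooxolan-3-yl}-3-methyl-6-oxohex-4-en-1-yl (2Z)-2-methylbut-2-enoate
Product: 25 (3aS,4R,6R,7E,9R,10Z,11aR)-6,9-dihydroxy-6,10-dimethyl-3-methylidene-2-oxo-2,3,3a,4,5,6,9,11a-octahydrocyclodeca[b]furan-4-yl (2Z)-2-methylbut-2-enoate, via alkenylchromium dichloride 24 (not isolated)
Conditions: CrCl2 (excess), NiCl2 (cat.), DMSO, rt, slow addition to 2 mM
Reagents that add atoms: none
Why: In this intramolecular Nozaki–Hiyama–Kishi reaction the alkenylchromium reagent forms with retention of the C4=C5 geometry and adds 1,2 to the enal, closing ring A at C3–C4 under high dilution; C3 is set by the ring-closing transition state, in which the cis-fused lactone and the C10 centre are expected to bias the enal face.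

**Step 16**
Reactants: 25 (3aS,4R,6R,7E,9R,10Z,11aR)-6,9-dihydroxy-6,10-dimethyl-3-methylidene-2-oxo-2,3,3a,4,5,6,9,11a-octahydrocyclodeca[b]furan-4-yl (2Z)-2-methylbut-2-enoate
Product: 26 (3aS,4R,6R,7E,9R,10Z,11aR)-9-(acetyloxy)-6-hydroxy-6,10-dimethyl-3-methylidene-2-oxo-2,3,3a,4,5,6,9,11a-octahydrocyclodeca[b]furan-4-yl (2Z)-2-methylbut-2-enoate (CNP0181631.1)
Conditions: Ac2O, pyridine, CH2Cl2, 0 °C → rt
Reagents that add atoms: acetic anhydride, CC(=O)OC(C)=O
Why: Acetylation of the secondary allylic C3 hydroxyl with Ac2O/pyridine should leave the tertiary C10 hydroxyl untouched and complete the target.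

**Compound list**

1 | (R)-(−)-linalool | CC(C)=CCC[C@@](C)(O)C=C | starting material
2 | triethyl{[(3R)-3,7-dimethylocta-1,6-dien-3-yl]oxy}silane | CC(C)=CCC[C@@](C)(O[Si](CC)(CC)CC)C=C | intermediate
3 | (4R)-4-methyl-4-[(triethylsilyl)oxy]hex-5-enal | O=CCC[C@@](C)(O[Si](CC)(CC)CC)C=C | intermediate
4 | (4R)-4-methyl-4-[(triethylsilyl)oxy]hexa-1,5-dien-1-yl nonafluorobutane-1-sulfonate (E/Z) | FC(F)(F)C(F)(F)C(F)(F)C(F)(F)S(=O)(=O)OC=CC[C@@](C)(O[Si](CC)(CC)CC)C=C | intermediate (not isolated)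
5 | triethyl{[(3R)-3-methylhex-1-en-5-yn-3-yl]oxy}silane | C#CC[C@@](C)(O[Si](CC)(CC)CC)C=C | intermediate
6 | but-2-yn-1-ol | CC#CCO | starting material
7 | cyclic vinylalanate Na[Al(OCH2CH2OCH3)2(OCH2CH=C(CH3))] | CC1=CCO[Al-]1(OCCOC)OCCOC.[Na+] | intermediate (not isolated)
8 | (2Z)-3-iodobut-2-en-1-ol | OC/C=C(/C)I | intermediate
9 | (2Z)-3-iodobut-2-enal | O=C/C=C(/C)I | intermediate
10 | methylzinc acetylide of 5 | C[Zn]C#CC[C@@](C)(O[Si](CC)(CC)CC)C=C | intermediate (not isolated)
11 | (2Z,4R,8R)-2-iodo-8-methyl-8-[(triethylsilyl)oxy]deca-2,9-dien-5-yn-4-ol | O[C@H](/C=C(/C)I)C#CC[C@@](C)(O[Si](CC)(CC)CC)C=C | intermediate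
12 | (2Z,4S,5Z,8R)-2-iodo-8-methyl-8-[(triethylsilyl)oxy]deca-2,5,9-trien-4-ol | O[C@H](/C=C(/C)I)/C=C\C[C@@](C)(O[Si](CC)(CC)CC)C=C | intermediate
13 | (1R,2Z)-3-iodo-1-[(2S,3R)-3-{(2R)-2-methyl-2-[(triethylsilyl)oxy]but-3-en-1-yl}oxiran-2-yl]but-2-en-1-ol | O[C@H](/C=C(/C)I)[C@@H]1O[C@@H]1C[C@@](C)(O[Si](CC)(CC)CC)C=C | intermediate
14 | (1R,2Z)-1-{(2S,3R)-3-[(2R)-2-hydroxy-2-methylbut-3-en-1-yl]oxiran-2-yl}-3-iodobut-2-en-1-ol | O[C@H](/C=C(/C)I)[C@@H]1O[C@@H]1C[C@@](C)(O)C=C | intermediate
15 | acrolein diethyl acetal (3,3-diethoxyprop-1-ene) | C=CC(OCC)OCC | starting material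
16 | (1R,2Z)-1-{(2S,3R)-3-[(2R,3E)-5,5-diethoxy-2-hydroxy-2-methylpent-3-en-1-yl]oxiran-2-yl}-3-iodobut-2-en-1-ol | O[C@H](/C=C(/C)I)[C@@H]1O[C@@H]1C[C@@](C)(O)/C=C/C(OCC)OCC | intermediate
17 | (diethoxyphosphoryl)acetic acid | CCOP(=O)(CC(=O)O)OCC | starting material
18 | (1R,2Z)-1-{(2R,3R)-3-[(2R,3E)-5,5-diethoxy-2-hydroxy-2-methylpent-3-en-1-yl]oxiran-2-yl}-3-iodobut-2-en-1-yl (diethoxyphosphoryl)acetate | CCOP(=O)(OCC)CC(=O)O[C@H](/C=C(/C)I)[C@@H]1O[C@@H]1C[C@@](C)(O)/C=C/C(OCC)OCC | intermediate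
19 | potassium salt of the α-(diethoxyphosphoryl) lactone (C11 carbanion, C8–OH free) | CCOP(=O)(OCC)[C-]1C(=O)O[C@H](/C=C(/C)I)[C@@H]1[C@H](O)C[C@@](C)(O)/C=C/C(OCC)OCC.[K+] | intermediate (not isolated)
20 | (4S,5S)-4-[(1R,3R,4E)-6,6-diethoxy-1,3-dihydroxy-3-methylhex-4-en-1-yl]-5-[(1Z)-2-iodoprop-1-en-1-yl]-3-methylideneoxolan-2-one | C=C1C(=O)O[C@H](/C=C(/C)I)[C@@H]1[C@H](O)C[C@@](C)(O)/C=C/C(OCC)OCC | intermediate
21 | angelic acid, (2Z)-2-methylbut-2-enoic acid | C/C=C(/C)C(=O)O | starting material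
22 | (1R,3R,4E)-6,6-diethoxy-3-hydroxy-1-{(2S,3S)-2-[(1Z)-2-iodoprop-1-en-1-yl]-4-methylidene-5-oxooxolan-3-yl}-3-methylhex-4-en-1-yl (2Z)-2-methylbut-2-enoate | C=C1C(=O)O[C@H](/C=C(/C)I)[C@@H]1[C@H](OC(=O)/C(C)=C\C)C[C@@](C)(O)/C=C/C(OCC)OCC | intermediate
23 | (1R,3R,4E)-3-hydroxy-1-{(2S,3S)-2-[(1Z)-2-iodoprop-1-en-1-yl]-4-methylidene-5-oxooxolan-3-yl}-3-methyl-6-oxohex-4-en-1-yl (2Z)-2-methylbut-2-enoate | C=C1C(=O)O[C@H](/C=C(/C)I)[C@@H]1[C@H](OC(=O)/C(C)=C\C)C[C@@](C)(O)/C=C/C=O | intermediate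
24 | alkenylchromium dichloride derived from 23 (CrCl2 in place of iodine at C4) | C=C1C(=O)O[C@H](/C=C(/C)[Cr](Cl)Cl)[C@@H]1[C@H](OC(=O)/C(C)=C\C)C[C@@](C)(O)/C=C/C=O | intermediate (not isolated)
25 | (3aS,4R,6R,7E,9R,10Z,11aR)-6,9-dihydroxy-6,10-dimethyl-3-methylidene-2-oxo-2,3,3a,4,5,6,9,11a-octahydrocyclodeca[b]furan-4-yl (2Z)-2-methylbut-2-enoate | C=C1C(=O)O[C@@H]2/C=C(/C)[C@H](O)/C=C/[C@](C)(O)C[C@@H](OC(=O)/C(C)=C\C)[C@H]12 | intermediate
26 | (3aS,4R,6R,7E,9R,10Z,11aR)-9-(acetyloxy)-6-hydroxy-6,10-dimethyl-3-methylidene-2-oxo-2,3,3a,4,5,6,9,11a-octahydrocyclodeca[b]furan-4-yl (2Z)-2-methylbut-2-enoate | C=C1C(=O)O[C@@H]2/C=C(/C)[C@H](OC(C)=O)/C=C/[C@](C)(O)C[C@@H](OC(=O)/C(C)=C\C)[C@H]12 | target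

**Step count and risks**

Total step count: 16. Longest linear sequence: 14 steps (steps 1–3 and 6–16, from (R)-linalool); the (Z)-3-iodobut-2-enal branch (steps 4 and 5) joins at step 6.

Steps most likely to fail:

1. Step 12 (key step). What may go wrong: the phosphonate carbanion may be too weak a nucleophile for the unactivated oxirane or may not reach the backside of C7. The freed C8 alkoxide may attack C12 (translactonisation to the 8,12-olide) or phosphorus (collapse to a cyclopropane). The endo mode at C8 may also compete. Fallback: it sets out from 16 and drops the phosphonate. O6 would be esterified with 3-oxo-3-[2-(trimethylsilyl)ethoxy]propanoic acid (DCC, DMAP) to give the mixed malonate F1. Its sodium enolate (NaH, THF), the classical epoxide-alkylating carbanion, should close ring B in the same exo sense to give the lactone ester F2. Bu4NF should unmask the lactone acid F3. The methylene would then be put on by decarboxylative Mannich methylenation (aqueous HCHO, Et2NH; then NaOAc, AcOH, warming), which comes back to the route at 20.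

2. Step 15. What may go wrong: intermolecular coupling (oligomerisation) in place of ring closure, and poor facial selectivity at C3 in the ring-closing addition. Fallback: it sets out from 23. The chromium-mediated closure would be used only to make the C3–C4 bond and would give the C3 epimer mixture F4. Oxidation with Dess–Martin periodinane would give the cross-conjugated dienone F5. C3 would then be set under reagent control by (S)-Me-CBS/catecholborane reduction (the α-methylated C4 alkenyl group taken as the larger substituent), which comes back to the route at 25.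

3. Step 6. What may go wrong: Z-to-E isomerisation of the β-iodo enal at the Lewis-acidic zinc centres and erosion of enantioselectivity. Fallback: it sets out from 5 and 9. The lithium acetylide of 5 (n-BuLi, THF, −78 °C) would add to 9 to give the C6 epimer mixture F6. MnO2 oxidation would give the ynone F7. C6 would then be set by (R)-Me-CBS/catecholborane reduction (the alkynyl group taken as the smaller substituent), which comes back to the route at 11.

**Further compounds**

F1 | step 12 | (1R,2Z)-1-{(2R,3R)-3-[(2R,3E)-5,5-diethoxy-2-hydroxy-2-methylpent-3-en-1-yl]oxiran-2-yl}-3-iodobut-2-en-1-yl 2-(trimethylsilyl)ethyl propanedioate | C[Si](C)(C)CCOC(=O)CC(=O)O[C@H](/C=C(/C)I)[C@@H]1O[C@@H]1C[C@@](C)(O)/C=C/C(OCC)OCC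
F2 | step 12 | 2-(trimethylsilyl)ethyl (4S,5S)-4-[(1R,3R,4E)-6,6-diethoxy-1,3-dihydroxy-3-methylhex-4-en-1-yl]-5-[(1Z)-2-iodoprop-1-en-1-yl]-2-oxooxolane-3-carboxylate (C3 epimers) | C[Si](C)(C)CCOC(=O)C1C(=O)O[C@H](/C=C(/C)I)[C@@H]1[C@H](O)C[C@@](C)(O)/C=C/C(OCC)OCC
F3 | step 12 | (4S,5S)-4-[(1R,3R,4E)-6,6-diethoxy-1,3-dihydroxy-3-methylhex-4-en-1-yl]-5-[(1Z)-2-iodoprop-1-en-1-yl]-2-oxooxolane-3-carboxylic acid (C3 epimers) | OC(=O)C1C(=O)O[C@H](/C=C(/C)I)[C@@H]1[C@H](O)C[C@@](C)(O)/C=C/C(OCC)OCC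
F4 | step 15 | C3 epimer mixture of 25 (configuration at C3 open) | C=C1C(=O)O[C@@H]2/C=C(/C)C(O)/C=C/[C@](C)(O)C[C@@H](OC(=O)/C(C)=C\C)[C@H]12
F5 | step 15 | (3aS,4R,6R,7E,10Z,11aR)-6-hydroxy-6,10-dimethyl-3-methylidene-2,9-dioxo-2,3,3a,4,5,6,9,11a-octahydrocyclodeca[b]furan-4-yl (2Z)-2-methylbut-2-enoate | C=C1C(=O)O[C@@H]2/C=C(/C)C(=O)/C=C/[C@](C)(O)C[C@@H](OC(=O)/C(C)=C\C)[C@H]12
F6 | step 6 | (2Z,8R)-2-iodo-8-methyl-8-[(triethylsilyl)oxy]deca-2,9-dien-5-yn-4-ol (C4 epimers) | OC(/C=C(/C)I)C#CC[C@@](C)(O[Si](CC)(CC)CC)C=C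
F7 | step 6 | (2Z,8R)-2-iodo-8-methyl-8-[(triethylsilyl)oxy]deca-2,9-dien-5-yn-4-one | O=C(/C=C(/C)I)C#CC[C@@](C)(O[Si](CC)(CC)CC)C=C
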